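The target is a head-to-tail dehydrodimer of davidigenin: the only bond not present in the monomer is the biaryl bond from C3 of ring B (p-alkylphenol) of one unit to C5′ of ring A (4-acylresorcinol) of the other, ortho to a hydroxyl on both rings. Everything rests on making this bond by a biomimetic anodic dehydrodimerisation of unprotected davidigenin, which turns two identical C15 monomers into the C30 target in one operation, without halide, boron or protecting group. The monomer itself supplies the selectivity: ring B is the easier ring to oxidise, ring A the better carbon nucleophile at C5′. Davidigenin is made in one step from resorcinol and phloretic acid.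

Key step: step 2

Remark: the SMILES carries no stereodescriptor; the molecule has no stereocentre and its di-ortho-substituted biaryl axis rotates freely, so the target is achiral and no stereocontrol is needed.

Step 1
Reactants: 1 resorcinol; 2 phloretic acid [3-(4-hydroxyphenyl)propanoic acid]
Product: 4 davidigenin [1-(2,4-dihydroxyphenyl)-3-(4-hydroxyphenyl)propan-1-one], via davidigenin difluoroboron chelate 3 (not isolated)
Conditions: 1 (1.5 equiv), BF3·OEt2 (neat, excess), 85 °C, N2; then 10% aq NaOAc, rt
Reagents that add atoms: none
Why: BF3-promoted Nencki-type Friedel–Crafts C-acylation of resorcinol by the free acid should occur at C4 (para to one OH, ortho to the other), where the ketone is held as the deactivated BF2 chelate 3 (boron and fluorine from BF3·OEt2) that blocks a second acylation and is hydrolysed by aqueous acetate, while resorcinol out-competes the far less nucleophilic p-alkylphenol ring of 2.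

Step 2
Reactants: 4 davidigenin (two molecules)
Product: 6 target [1-(2,4-dihydroxyphenyl)-3-{2′,4′,6-trihydroxy-5′-[3-(4-hydroxyphenyl)propanoyl]-[1,1′-biphenyl]-3-yl}propan-1-one], via cyclohexadienone keto tautomer 5 (not isolated)
Conditions: constant-current electrolysis, undivided cell, boron-doped diamond anode, Pt cathode, Bu3NMe+ MeOSO3− (0.1 M), HFIP/MeOH 9:1, 50 °C, charge limited to ca. 0.8 F per mol of 4; unreacted 4 recovered and recycled
Reagents that add atoms: none
Why: Anodic one-electron oxidation with loss of a proton converts the p-alkylphenol ring B of one molecule of 4 into a phenoxyl radical, whose ortho carbon C3 is attacked by C5′ of the 4-acylresorcinol ring A of a second, unoxidised molecule; loss of a further electron and proton rearomatises ring A to give keto tautomer 5, which enolises to biphenol 6, while the protons are reduced to H2 at the cathode. The closest known reaction type is the anodic dehydrogenative phenol–phenol or phenol–arene cross-coupling on boron-doped diamond in HFIP, the electrochemical counterpart of biomimetic oxidative phenol coupling. No ring is closed and no stereocentre survives: the one sp3 carbon of 5 is erased on tautomerisation and the di-ortho-substituted biaryl axis of 6 rotates freely. The step needs cross (B to A) over homo (B to B, A to A) coupling, and this should be secured by the acyl group, which raises the oxidation potential of ring A yet leaves its C5′ doubly oxygen-activated (ortho to 4′-OH, para to the chelated 2′-OH), whereas ring B is the easier ring to oxidise but only singly activated as a nucleophile, so the radical and nucleophile roles fall to different rings of the same monomer. It also needs C5′ over C3′ and ortho C–C over C–O or ipso attack: C3′ lies between two oxygens and would give a tri-ortho-substituted biaryl, the para position of ring B is blocked by the chain, and HFIP is expected to favour C–C coupling of the hydrogen-bonded phenoxyl radical. Because 6 should be easier to oxidise than 4, the charge is limited to partial conversion and unreacted 4 is recycled; isomeric dimers are expected as co-products and would be removed by chromatography.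

Compound list
1 | resorcinol (benzene-1,3-diol) | Oc1cccc(O)c1 | starting material
2 | phloretic acid, 3-(4-hydroxyphenyl)propanoic acid | OC(=O)CCc1ccc(O)cc1 | starting material
3 | davidigenin difluoroboron chelate (O,O-BF2 complex of the 2′-hydroxy ketone; not isolated) | F[B-]1(F)Oc2cc(O)ccc2C(CCc2ccc(O)cc2)=[O+]1 | intermediate
4 | davidigenin, 1-(2,4-dihydroxyphenyl)-3-(4-hydroxyphenyl)propan-1-one | O=C(CCc1ccc(O)cc1)c1ccc(O)cc1O | intermediate
5 | keto tautomer of 6 (ring B as 6-aryl-cyclohexa-2,4-dien-1-one; transient, racemic at its sp3 carbon; not isolated) | O=C1C=CC(CCC(=O)c2ccc(O)cc2O)=CC1c1cc(C(=O)CCc2ccc(O)cc2)c(O)cc1O | intermediate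
6 | target, 1-(2,4-dihydroxyphenyl)-3-{2′,4′,6-trihydroxy-5′-[3-(4-hydroxyphenyl)propanoyl]-[1,1′-biphenyl]-3-yl}propan-1-one (achiral) | O=C(CCc1ccc(O)c(-c2cc(C(=O)CCc3ccc(O)cc3)c(O)cc2O)c1)c1ccc(O)cc1O | target

Total step count: 2
Longest linear sequence: 2 steps

Steps most likely to fail (the route has only two steps, so both are ranked, the riskier first):

1. Step 2. The radical–nucleophile coupling may lose regiocontrol in three ways: homocoupling between two B rings, attack at C3′ instead of C5′, and C–O coupling. The product may also be over-oxidised to oligomers, and the benzylic position may be oxidised through a quinone methide. Fallback (Suzuki–Miyaura biaryl synthesis, known chemistry; sets out from 4 for the ring-A partner and from 2 and 1 for the ring-B partner, and comes back at 6):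
   - Ring-A partner: 4 is protected at the two non-chelated hydroxyls (MOMCl, K2CO3, acetone, rt) to give 4,4′-bis(methoxymethyl) davidigenin F1. NBS (MeCN, 0 °C to rt) should brominate the doubly oxygen-activated ring A at C5′ to give the 5′-bromide F2. Miyaura borylation (B2pin2, Pd(dppf)Cl2, KOAc, dioxane, 90 °C) gives the 5′-pinacol boronate F3.
   - Ring-B partner: 2 is mono-brominated ortho to the hydroxyl (Br2, AcOH, rt) to give 3-(3-bromo-4-hydroxyphenyl)propanoic acid F4. F4 acylates 1 under the conditions of step 1 to give 3-bromodavidigenin F5.
   - Coupling and release: Suzuki–Miyaura coupling of F3 with F5 (Pd(OAc)2, SPhos, K3PO4, dioxane/H2O, 80 °C) should give the bis(methoxymethyl) ether of the target F6. HCl in MeOH (rt to 40 °C) then releases 6.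

2. Step 1. The phenolic acid may acylate itself to oligoesters, resorcinol may be acylated a second time at C6, and hydrolysis of the boron chelate may be incomplete. Fallback (aldol condensation and hydrogenation instead of acylation with the phenolic acid; sets out from 1 and comes back at 4): Nencki acetylation of 1 (AcOH, ZnCl2, 140 °C) gives 2,4-dihydroxyacetophenone F7. Claisen–Schmidt condensation with 4-hydroxybenzaldehyde (KOH, aq EtOH, rt to 60 °C, then acidification) gives (E)-isoliquiritigenin F8. Hydrogenation of the enone C=C only (H2 1 atm, Pd/C, EtOAc, rt) gives 4.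

Further compounds
F1 | step 2 | 4,4′-bis(methoxymethyl) davidigenin, 1-[2-hydroxy-4-(methoxymethoxy)phenyl]-3-[4-(methoxymethoxy)phenyl]propan-1-one | O=C(CCc1ccc(OCOC)cc1)c1ccc(OCOC)cc1O
F2 | step 2 | 5′-bromo-4,4′-bis(methoxymethyl) davidigenin | O=C(CCc1ccc(OCOC)cc1)c1cc(Br)c(OCOC)cc1O
F3 | step 2 | 5′-(4,4,5,5-tetramethyl-1,3,2-dioxaborolan-2-yl)-4,4′-bis(methoxymethyl) davidigenin | O=C(CCc1ccc(OCOC)cc1)c1cc(B2OC(C)(C)C(C)(C)O2)c(OCOC)cc1O
F4 | step 2 | 3-(3-bromo-4-hydroxyphenyl)propanoic acid | OC(=O)CCc1ccc(O)c(Br)c1
F5 | step 2 | 3-bromodavidigenin, 3-(3-bromo-4-hydroxyphenyl)-1-(2,4-dihydroxyphenyl)propan-1-one | O=C(CCc1ccc(O)c(Br)c1)c1ccc(O)cc1O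
F6 | step 2 | bis(methoxymethyl) ether of the target (MOM on the 2′- and 4-oxygens of the lower davidigenin unit, i.e. on the biaryl-ortho OH of its ring A and on its ring-B OH) | O=C(CCc1ccc(O)c(-c2cc(C(=O)CCc3ccc(OCOC)cc3)c(OCOC)cc2O)c1)c1ccc(O)cc1O
F7 | step 1 | 2,4-dihydroxyacetophenone | CC(=O)c1ccc(O)cc1O
F8 | step 1 | (E)-isoliquiritigenin, (E)-1-(2,4-dihydroxyphenyl)-3-(4-hydroxyphenyl)prop-2-en-1-one | O=C(/C=C/c1ccc(O)cc1)c1ccc(O)cc1O
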